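Locants used below: coumarin numbering (O1, C2 … C8a) with ring A the benzene ring and ring B the lactone ring; ring C is the pyranone, numbered O1', C2' (bonded to C3), C3', C4' (C=O), C5', C6' (CH–CH3); the side chain is C1'' (CH2), C2'' (carbinol), C3''.

## Analysis of the target

The target is a 2H-chromen-2-one whose ring A is a hexasubstituted benzene: C5 bears a (2S)-2-hydroxypropyl chain, C6 and C8 bear methyl groups, C7 a free phenol, and C8a and C4a carry the fused lactone ring B. C3 is joined to C2' of ring C, a 2,3-dihydro-4H-pyran-4-one that is a cyclic vinylogous ester with a methyl-bearing stereocentre at C6' (R). The two stereocentres, C2'' (S) and C6' (R), lie eight bonds apart on either side of the flat coumarin, so neither can steer the other. Each must come from a reagent or from the chiral pool, and an error at either gives a diastereomer that would be very hard to remove. Ring C is the fragile part: as a β-alkoxy enone it can open by retro-oxa-Michael reaction under base (eroding C6'), exchange with amines at C2' and hydrolyse in strong acid, and the C3=C4 bond is a doubly activated acceptor close to the C2'' hydroxyl. Aryl ether cleavage or strong hydride after ring C is in place is therefore excluded. The main difficulty is ring A: six contiguous, different substituents cannot be completed by substitution on an arene that is already crowded. The strategy rests on the C4a–C5 edge, whose two carbons carry C4 (carbonyl oxidation level) and C1'' (a methylene); this is the ortho acyl/alkyl pair left when an aryne inserts into a C–C bond of a malonic ester. The homophthalate so formed folds into a 3-methyl-3,4-dihydroisocoumarin, in which one lactone masks both the future C4 aldehyde and the C2'' carbinol.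

## Retrosynthetic reasoning

**32 ⇒ 21 + 29.** Ring B is opened at C3=C4 and at O1–C2. Cutting here, and not inside ring C, lets both stereocentres arrive in finished fragments and keeps ring C away from every strongly acidic, basic or reducing step. No protecting group is needed, because lactol 21 (open form 30) is a salicylaldehyde with the C2'' hydroxyl already free. Forward, the methylene of 29 must condense with the aldehyde carbon (via 31) and the C8a phenol must close onto the ester, under amine catalysis mild enough to leave C6' alone.

**29 ⇒ 27 ⇒ 24 + 25; 24 ⇒ 23 ⇒ 22.** Ring C is opened at O1'–C2' to the δ-hydroxy diketo ester 28 (silylated form 27). Its C3'–C4' bond is then cut to the dianion 26 of methyl acetoacetate 25 and Weinreb amide 24. C6' is thereby bought with methyl (3R)-3-hydroxybutanoate 22, and 25 supplies C2', C3' and the future C3 and C2 of the coumarin. Forward, a γ-acylation is followed by an acid-mediated ring closure in which the C6'–O bond is never broken.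

**21 ⇒ 18 ⇒ 17.** These are functional-group changes only: C4 goes back from lactol to lactone and the two phenols go back to methyl ethers. Ether cleavage is placed on 17 because it is the most robust compound of the route and because the C8a oxygen must be free before ring B can close; after ring C is present it would no longer be possible. The hydride step must stop at the hemiacetal on a ring that ionises easily at C4, so the phenols are masked in the flask (19, 20) while it runs.

**17 ⇒ 15 ⇒ 14 ⇒ 13.** The lactone C–O bond is opened to hydroxy ester 16 and the carbinol is traced to methyl ketone 15, so that C2'' is set by a reagent-controlled carbonyl reduction. The C2''–C3'' bond is then cut (methyl nucleophile on Weinreb amide 14), which leads to diester 13. The two esters of 13 differ enough without protection: the benzoate is flanked by a methoxy group and the acetate arm, so only the aliphatic ester is attacked.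

**13 ⇒ 9 + 10 (key disconnection).** C5–C1'' and C4a–C4 are cut together, giving dimethyl malonate 10 and aryne 11, which is released from silyl triflate 9. This places the last two ring substituents at a stage where substitution on the intact arene would be blocked; the aryne reacts through strain, not accessibility. Forward, the carbanion of 10 must add to C5, guided by the methoxy group next to C4a, and the acyl group must then transfer to C4a through 12.

**9 ⇒ 5 ⇒ 4 ⇒ 3 ⇒ 2 ⇒ 1.** The C–Si bond comes from silyl ether 6 of bromophenol 5 by bromine–lithium exchange and O-to-C silyl shift (7, 8). Bromine enters at the only free ring position of phenol 4. The two ring methyl groups (future C8 and C6 methyls) are traced to the formyl groups of 1 and 3. Regiochemistry is unambiguous because 2 is symmetric.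

## Alternatives that were turned down

**Alternative 1:** Ring A itself is disconnected at C7–C8, C8a–C4a and C6–C7, giving cyclobutenone A2 and siloxyalkyne A3. Heating the two should start a cascade of two four-electron ring openings, a [2+2] addition and a six-electron ring closure that ends in the resorcinol mono-silyl ether A1.
- For: the C2'' stereocentre is carried in from the chiral pool, so no asymmetric reduction is needed. The two ring oxygens are born differentiated (free C7–OH, silylated C8a–O). On this point it is stronger than the chosen route, which brings both oxygens as methyl ethers and pays with a Lewis-acid demethylation (step 11).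
- Against: A1 is only pentasubstituted. C4a is still a C–H, so C4 would have to be added by formylation at the one open position, between the silyloxy group and the branched chain. A2 is not a catalogue compound and needs several steps with the silyloxypropyl chain attached; A3 is a moisture-sensitive ynol ether.
- Comparison: the chosen insertion sets the C4a and C5 carbons in one operation on a ring made from a catalogue phenol by routine steps. The benzannulation would need at least as many steps and leaves the hardest bond, C4a–C4, to a substitution on a crowded ring.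

**Alternative 2:** The cut is at C3'–C4' and C4'–C5', around the ring C carbonyl. Alkyne A5, carbon monoxide A6 and iodide A7 would be joined under palladium catalysis and light to the open-chain ynone A4, which after desilylation should close ring C by 6-endo oxa-Michael addition.
- For: late and convergent; C6' comes from the chiral pool as in the chosen route; ring C never meets an amine base, which is an advantage over step 17.
- Against: it presupposes the complete hexasubstituted coumarin A5 and so does not address ring A at all. The alkyl partner A7 carries β-hydrogens and a β-silyloxy group, both open to elimination at the metal. A5 and A4 are acceptors, three silyl ethers must be put on and removed, and a toxic gas is handled.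
- Comparison: as a way to ring C it is about as convergent as step 17 but costs extra steps (terminal alkyne on the coumarin, three protections, cyclisation). The chosen route makes ring C in a four-step branch from 22 and joins it by a metal-free condensation without protection, and answers the base-sensitivity concern with a fallback.

**Alternative 3:** C5'–C6' and O1'–C2' are cut. The bis(silyloxy)diene A9 on the coumarin and acetaldehyde A10 would combine under a chiral tetravalent titanium Lewis acid and then acid (hetero-Diels–Alder or aldol–cyclisation) to give A8, the bis-silyl ether of the target.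
- For: ring C and C6' are made in one catalytic operation at the end, with no chiral building block. In step economy for ring C it beats the branch 22 → 29.
- Against: A10 is small, volatile and enolisable, so facial discrimination (methyl against hydrogen) is difficult. Any shortfall appears as the C6' epimer, and with C2'' eight bonds away the epimers would be practically inseparable. A9 is a hydrolytically labile bis-silyl enol ether conjugated to an acceptor, and it again needs the finished ring A.
- Comparison: the chosen strategy buys C6' enantiopure with 22 and avoids a late epimer problem, at the price of a longer branch.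

Key step: step 7

Assumptions: aldehyde 1 is taken as a catalogue compound. Lactol 21 and hydroxy-aldehyde 30 are ring–chain tautomers; 21 is drawn closed (mixture of C1 epimers) and either form serves in step 17.

## Route

Step 1
Reactants: 1 4-hydroxy-2,6-dimethoxybenzaldehyde
Product: 2 3,5-dimethoxy-4-methylphenol
Conditions: H2 (3 bar), Pd/C, AcOH, HCl (cat.), 25 °C
Reagents that add atoms: none
Why: Benzylic hydrogenolysis: the aldehyde is hydrogenated to the benzylic alcohol, which, para to OH and flanked by two methoxy groups, ionises readily in acid and is reduced on to the methyl group. The arene and the ethers should survive at low pressure.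

Step 2
Reactants: 2 3,5-dimethoxy-4-methylphenol
Product: 3 6-hydroxy-2,4-dimethoxy-3-methylbenzaldehyde
Conditions: MgCl2, Et3N, (CH2O)n, MeCN, reflux; then 1 M HCl
Reagents that add atoms: paraformaldehyde (as formaldehyde), C=O
Why: Casnati–Skattebøl ortho-formylation: the magnesium phenoxide delivers formaldehyde only to an ortho carbon, and the two ortho positions of 2 are equivalent. A second formaldehyde oxidises the benzylic alkoxide to the aldehyde by hydride transfer.

Step 3
Reactants: 3 6-hydroxy-2,4-dimethoxy-3-methylbenzaldehyde
Product: 4 3,5-dimethoxy-2,4-dimethylphenol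
Conditions: H2 (3 bar), Pd/C, AcOH, HCl (cat.), 25 °C
Reagents that add atoms: none
Why: The same benzylic hydrogenolysis as step 1, here on a salicylaldehyde whose benzylic alcohol is activated by the ortho hydroxyl and the ortho/para methoxy groups.

Step 4
Reactants: 4 3,5-dimethoxy-2,4-dimethylphenol
Product: 5 2-bromo-3,5-dimethoxy-4,6-dimethylphenol
Conditions: NBS, MeCN, −20 → 0 °C
Reagents that add atoms: N-bromosuccinimide, O=C1CCC(=O)N1Br
Why: Electrophilic aromatic bromination at the single remaining ring C–H, which is ortho to OH and OMe and para to the other OMe. One equivalent at low temperature should avoid oxidation of the electron-rich phenol.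

Step 5
Reactants: 5 2-bromo-3,5-dimethoxy-4,6-dimethylphenol
Product: 6 (2-bromo-3,5-dimethoxy-4,6-dimethylphenoxy)trimethylsilane
Conditions: (Me3Si)2NH, THF, 70 °C; evaporate
Reagents that add atoms: hexamethyldisilazane, C[Si](C)(C)N[Si](C)(C)C
Why: Neutral O-silylation of a phenol; the only by-product is a gas, so the moisture-sensitive silyl ether can be used crude.

Step 6
Reactants: 6 (2-bromo-3,5-dimethoxy-4,6-dimethylphenoxy)trimethylsilane
Product: 9 3,5-dimethoxy-2,4-dimethyl-6-(trimethylsilyl)phenyl trifluoromethanesulfonate, via aryllithium 7 (not isolated), via lithium phenoxide 8 (not isolated)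
Conditions: n-BuLi, THF, −100 °C; then Tf2O, −100 → 25 °C
Reagents that add atoms: trifluoromethanesulfonic anhydride, O=S(=O)(OS(=O)(=O)C(F)(F)F)C(F)(F)F
Why: Bromine–lithium exchange gives 7, which undergoes a 1,3 O-to-C silyl shift (retro-Brook rearrangement) driven by formation of the lithium phenoxide 8. Trapping 8 with the anhydride is the standard entry to ortho-silylaryl triflates.

Step 7
Reactants: 9 3,5-dimethoxy-2,4-dimethyl-6-(trimethylsilyl)phenyl trifluoromethanesulfonate, 10 dimethyl malonate
Product: 13 methyl 4,6-dimethoxy-2-(2-methoxy-2-oxoethyl)-3,5-dimethylbenzoate, via aryne 11 (not isolated), via benzocyclobutenoxide 12 (not isolated)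
Conditions: CsF, MeCN, 60–80 °C
Reagents that add atoms: none
Why: Fluoride attacks silicon in 9 and triflate departs, releasing aryne 11 with its strained bond between C4a and C5. The caesium enolate of 10 adds through carbon to C5, and the aryl anion thus formed at C4a attacks an ester carbonyl of the same malonate unit in a 4-exo-trig closure to give benzocyclobutenoxide 12. Alkoxide 12 fragments by breaking the former malonate C–C bond, which leaves CO2Me on C4a and, after protonation of the resulting ester enolate, the CH2CO2Me arm on C5; the net change is insertion of the aryne into a C–C σ bond, the acyl-alkylation of arynes that is established for malonates and β-keto esters. No ring remains in 13 (the four-membered ring is only a relay) and no stereocentre is formed. The step needs one selectivity, the site of addition to the unsymmetrical aryne: the methoxy group on C8a, by σ-withdrawal, bends the aryne so that C5 is its flatter, more electrophilic end and the charge building up at C4a lies next to the C–O bond, which should outweigh the steric cost of the C6 methyl beside C5. Acyl transfer competes with protonation of the C4a anion (simple α-arylation of 10); an aprotic medium and a modest excess of 10 should favour insertion. Because the aryne reacts through strain release, both carbons enter positions where substitution chemistry would be blocked by crowding.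

Step 8
Reactants: 13 methyl 4,6-dimethoxy-2-(2-methoxy-2-oxoethyl)-3,5-dimethylbenzoate
Product: 14 methyl 4,6-dimethoxy-2-{2-[methoxy(methyl)amino]-2-oxoethyl}-3,5-dimethylbenzoate
Conditions: MeNH(OMe)·HCl, i-PrMgCl, THF, −20 °C; then 1 M HCl
Reagents that add atoms: N,O-dimethylhydroxylamine hydrochloride, CNOC.Cl
Why: Direct aminolysis of an ester by the chloromagnesium amide of N,O-dimethylhydroxylamine. The aliphatic ester should react while the benzoate, flanked by OMe and the acetate arm, is shielded.

Step 9
Reactants: 14 methyl 4,6-dimethoxy-2-{2-[methoxy(methyl)amino]-2-oxoethyl}-3,5-dimethylbenzoate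
Product: 15 methyl 4,6-dimethoxy-3,5-dimethyl-2-(2-oxopropyl)benzoate
Conditions: MeMgBr, THF, 0 °C; then 1 M HCl
Reagents that add atoms: methylmagnesium bromide, C[Mg]Br
Why: Weinreb ketone synthesis: the chelated tetrahedral intermediate prevents over-addition and releases the methyl ketone only on work-up. The di-ortho-substituted benzoate should not be attacked at this temperature.

Step 10
Reactants: 15 methyl 4,6-dimethoxy-3,5-dimethyl-2-(2-oxopropyl)benzoate
Product: 17 (3S)-6,8-dimethoxy-3,5,7-trimethyl-3,4-dihydro-1H-isochromen-1-one, via hydroxy ester 16 (not isolated)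
Conditions: ADH-A (alcohol dehydrogenase of Rhodococcus ruber), NADH (cat.), i-PrOH, phosphate buffer pH 7.5, 30 °C; then TsOH (cat.), toluene, 80 °C
Reagents that add atoms: none
Why: Enzymatic carbonyl reduction following the Prelog rule: hydride from NADH goes to the Re face of the methyl ketone (CH2Ar as the large group), giving the (S)-carbinol 16; 1-arylpropan-2-ones with an ortho ester are an established substrate class. An enzyme is chosen because transfer-hydrogenation catalysts of the ruthenium–diamine type rely on a conjugated aryl group for facial control and discriminate poorly between methyl and benzyl. Acid then closes the lactone by acyl substitution without touching C3.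

Step 11
Reactants: 17 (3S)-6,8-dimethoxy-3,5,7-trimethyl-3,4-dihydro-1H-isochromen-1-one
Product: 18 (3S)-6,8-dihydroxy-3,5,7-trimethyl-3,4-dihydro-1H-isochromen-1-one
Conditions: BBr3, CH2Cl2, −78 → 0 °C; then H2O
Reagents that add atoms: none
Why: Lewis-acid cleavage of aryl methyl ethers: the C8 ether is assisted by chelation to the lactone carbonyl and the C6 ether is twisted out of conjugation by its two ortho methyl groups, so both should cleave at low temperature. Alkyl–oxygen cleavage of the lactone would need substitution at a secondary carbon and should be slower, so C3 is retained.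

Step 12
Reactants: 18 (3S)-6,8-dihydroxy-3,5,7-trimethyl-3,4-dihydro-1H-isochromen-1-one
Product: 21 (3S)-3,5,7-trimethyl-3,4-dihydro-1H-isochromene-1,6,8-triol, via bis-silyl lactone 19 (not isolated), via bis-silyl lactol 20 (not isolated)
Conditions: (Me3Si)2NH, Me3SiCl (cat.), MeCN, 60 °C, evaporate; i-Bu2AlH, CH2Cl2, −78 °C; MeOH, aq. KNaC4H4O6; K2CO3 (cat.), MeOH, 0 °C
Reagents that add atoms: none
Why: Partial reduction of a lactone to the lactol through an aluminium hemiacetal that is stable at −78 °C. Transient silylation avoids aluminium phenoxides, which would deactivate the carbonyl and could expel the hemiacetal oxygen (quinone-methide formation and over-reduction); mild methanolysis then frees both phenols.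

Step 13
Reactants: 22 methyl (3R)-3-hydroxybutanoate
Product: 23 methyl (3R)-3-[(tert-butyldimethylsilyl)oxy]butanoate
Conditions: TBSCl, imidazole, DMF, 25 °C
Reagents that add atoms: tert-butyldimethylsilyl chloride, CC(C)(C)[Si](C)(C)Cl
Why: Standard silylation of a secondary alcohol; it blocks the hydroxyl against the strongly basic steps that follow and does not touch the stereocentre.

Step 14
Reactants: 23 methyl (3R)-3-[(tert-butyldimethylsilyl)oxy]butanoate
Product: 24 (3R)-3-[(tert-butyldimethylsilyl)oxy]-N-methoxy-N-methylbutanamide
Conditions: MeNH(OMe)·HCl, i-PrMgCl, THF, −20 °C; then 1 M HCl (cold)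
Reagents that add atoms: N,O-dimethylhydroxylamine hydrochloride, CNOC.Cl
Why: The same ester aminolysis as step 8; at low temperature the magnesium amide should add to the carbonyl faster than it deprotonates the α-carbon, so β-elimination of the silyloxy group is not expected.

Step 15
Reactants: 24 (3R)-3-[(tert-butyldimethylsilyl)oxy]-N-methoxy-N-methylbutanamide, 25 methyl acetoacetate
Product: 27 methyl (7R)-7-[(tert-butyldimethylsilyl)oxy]-3,5-dioxooctanoate, via acetoacetate dianion 26 (not isolated)
Conditions: LiN(i-Pr)2 (2 equiv. on 25), THF, −78 → 0 °C; then 24, −78 → 0 °C; then 1 M HCl (cold)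
Reagents that add atoms: none
Why: γ-Acylation of an acetoacetate dianion: the terminal carbanion of 26 is the more nucleophilic site. The stable tetrahedral adduct of the Weinreb amide prevents both over-addition and quenching of the dianion by the more acidic product.

Step 16
Reactants: 27 methyl (7R)-7-[(tert-butyldimethylsilyl)oxy]-3,5-dioxooctanoate
Product: 29 methyl 2-[(2R)-2-methyl-4-oxo-3,4-dihydro-2H-pyran-6-yl]acetate, via hydroxy diketo ester 28 (not isolated)
Conditions: CF3CO2H, CH2Cl2, H2O (trace), 0 → 25 °C
Reagents that add atoms: none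
Why: Acid removes the silyl group; the freed hydroxyl of 28 adds to the C3 ketone, the only carbonyl it can reach through a six-membered ring (6-exo-trig). Dehydration of the hemiketal gives the endocyclic vinylogous ester, and the C–O bond at the stereocentre is never broken.

Step 17
Reactants: 21 (3S)-3,5,7-trimethyl-3,4-dihydro-1H-isochromene-1,6,8-triol, 29 methyl 2-[(2R)-2-methyl-4-oxo-3,4-dihydro-2H-pyran-6-yl]acetate
Product: 32 7-hydroxy-5-[(2S)-2-hydroxypropyl]-6,8-dimethyl-3-[(2R)-2-methyl-4-oxo-3,4-dihydro-2H-pyran-6-yl]-2H-chromen-2-one, via hydroxy aldehyde 30 (not isolated), via arylidene ester 31 (not isolated)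
Conditions: piperidine (cat.), AcOH (cat.), EtOH, 25–50 °C
Reagents that add atoms: none
Why: Knoevenagel condensation followed by lactonisation: the methylene of 29 is activated by its ester and, vinylogously, by the C4' ketone, and condenses with the open form 30 under iminium catalysis to give 31. The C8a phenol then closes ring B onto the cis ester with loss of the ester alcohol; this irreversible step should drain any reversible oxa-Michael adducts. Both stereocentres are spectators.

## Compound list

1 | 4-hydroxy-2,6-dimethoxybenzaldehyde | COc1cc(O)cc(OC)c1C=O | starting material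
2 | 3,5-dimethoxy-4-methylphenol | COc1cc(O)cc(OC)c1C | intermediate
3 | 6-hydroxy-2,4-dimethoxy-3-methylbenzaldehyde | COc1cc(O)c(C=O)c(OC)c1C | intermediate
4 | 3,5-dimethoxy-2,4-dimethylphenol | COc1cc(O)c(C)c(OC)c1C | intermediate
5 | 2-bromo-3,5-dimethoxy-4,6-dimethylphenol | COc1c(Br)c(O)c(C)c(OC)c1C | intermediate
6 | (2-bromo-3,5-dimethoxy-4,6-dimethylphenoxy)trimethylsilane | COc1c(Br)c(O[Si](C)(C)C)c(C)c(OC)c1C | intermediate
7 | [2,4-dimethoxy-3,5-dimethyl-6-(trimethylsilyloxy)phenyl]lithium (formed in the flask) | COc1c([Li])c(O[Si](C)(C)C)c(C)c(OC)c1C | intermediate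
8 | lithium 3,5-dimethoxy-2,4-dimethyl-6-(trimethylsilyl)phenoxide (formed in the flask) | COc1c(C)c(OC)c(C)c([O-])c1[Si](C)(C)C.[Li+] | intermediate
9 | 3,5-dimethoxy-2,4-dimethyl-6-(trimethylsilyl)phenyl trifluoromethanesulfonate | COc1c(C)c(OC)c(C)c(OS(=O)(=O)C(F)(F)F)c1[Si](C)(C)C | intermediate
10 | dimethyl malonate | COC(=O)CC(=O)OC | starting material
11 | 3,5-dimethoxy-4,6-dimethylbenzyne (formed in the flask) | COC1=C(C)C(OC)=C(C)C#C1 | intermediate
12 | caesium 3,5,7-trimethoxy-8-(methoxycarbonyl)-2,4-dimethylbicyclo[4.2.0]octa-1,3,5-trien-7-olate (formed in the flask) | COc1c(C)c(OC)c(C)c2c1C([O-])(OC)C2C(=O)OC.[Cs+] | intermediate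
13 | methyl 4,6-dimethoxy-2-(2-methoxy-2-oxoethyl)-3,5-dimethylbenzoate | COC(=O)Cc1c(C)c(OC)c(C)c(OC)c1C(=O)OC | intermediate
14 | methyl 4,6-dimethoxy-2-{2-[methoxy(methyl)amino]-2-oxoethyl}-3,5-dimethylbenzoate | CON(C)C(=O)Cc1c(C)c(OC)c(C)c(OC)c1C(=O)OC | intermediate
15 | methyl 4,6-dimethoxy-3,5-dimethyl-2-(2-oxopropyl)benzoate | CC(=O)Cc1c(C)c(OC)c(C)c(OC)c1C(=O)OC | intermediate
16 | methyl 2-[(2S)-2-hydroxypropyl]-4,6-dimethoxy-3,5-dimethylbenzoate (formed in the flask) | C[C@H](O)Cc1c(C)c(OC)c(C)c(OC)c1C(=O)OC | intermediate
17 | (3S)-6,8-dimethoxy-3,5,7-trimethyl-3,4-dihydro-1H-isochromen-1-one | C[C@H]1Cc2c(C)c(OC)c(C)c(OC)c2C(=O)O1 | intermediate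
18 | (3S)-6,8-dihydroxy-3,5,7-trimethyl-3,4-dihydro-1H-isochromen-1-one | C[C@H]1Cc2c(C)c(O)c(C)c(O)c2C(=O)O1 | intermediate
19 | (3S)-3,5,7-trimethyl-6,8-bis(trimethylsilyloxy)-3,4-dihydro-1H-isochromen-1-one (formed in the flask) | C[C@H]1Cc2c(C)c(O[Si](C)(C)C)c(C)c(O[Si](C)(C)C)c2C(=O)O1 | intermediate
20 | (3S)-3,5,7-trimethyl-6,8-bis(trimethylsilyloxy)-3,4-dihydro-1H-isochromen-1-ol (formed in the flask, held as its aluminium alkoxide until work-up; C1 epimers) | C[C@H]1Cc2c(C)c(O[Si](C)(C)C)c(C)c(O[Si](C)(C)C)c2C(O)O1 | intermediate
21 | (3S)-3,5,7-trimethyl-3,4-dihydro-1H-isochromene-1,6,8-triol (C1 epimers; ring–chain tautomer of 30) | C[C@H]1Cc2c(C)c(O)c(C)c(O)c2C(O)O1 | intermediate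
22 | methyl (3R)-3-hydroxybutanoate | C[C@@H](O)CC(=O)OC | starting material
23 | methyl (3R)-3-[(tert-butyldimethylsilyl)oxy]butanoate | C[C@@H](O[Si](C)(C)C(C)(C)C)CC(=O)OC | intermediate
24 | (3R)-3-[(tert-butyldimethylsilyl)oxy]-N-methoxy-N-methylbutanamide | C[C@@H](O[Si](C)(C)C(C)(C)C)CC(=O)N(C)OC | intermediate
25 | methyl acetoacetate | CC(=O)CC(=O)OC | starting material
26 | dilithium dianion of methyl acetoacetate (formed in the flask) | [Li+].[Li+].[CH2-]C(=O)[CH-]C(=O)OC | intermediate
27 | methyl (7R)-7-[(tert-butyldimethylsilyl)oxy]-3,5-dioxooctanoate | C[C@@H](O[Si](C)(C)C(C)(C)C)CC(=O)CC(=O)CC(=O)OC | intermediate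
28 | methyl (7R)-7-hydroxy-3,5-dioxooctanoate (formed in the flask) | C[C@@H](O)CC(=O)CC(=O)CC(=O)OC | intermediate
29 | methyl 2-[(2R)-2-methyl-4-oxo-3,4-dihydro-2H-pyran-6-yl]acetate | COC(=O)CC1=CC(=O)C[C@@H](C)O1 | intermediate
30 | 2,4-dihydroxy-6-[(2S)-2-hydroxypropyl]-3,5-dimethylbenzaldehyde (formed in the flask) | C[C@H](O)Cc1c(C)c(O)c(C)c(O)c1C=O | intermediate
31 | methyl 3-{2,4-dihydroxy-6-[(2S)-2-hydroxypropyl]-3,5-dimethylphenyl}-2-[(2R)-2-methyl-4-oxo-3,4-dihydro-2H-pyran-6-yl]prop-2-enoate (formed in the flask; alkene geometry not fixed) | COC(=O)C(=Cc1c(O)c(C)c(O)c(C)c1C[C@H](C)O)C1=CC(=O)C[C@@H](C)O1 | intermediate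
32 | 7-hydroxy-5-[(2S)-2-hydroxypropyl]-6,8-dimethyl-3-[(2R)-2-methyl-4-oxo-3,4-dihydro-2H-pyran-6-yl]-2H-chromen-2-one | Cc1c(O)c(C)c2oc(=O)c(C3=CC(=O)C[C@@H](C)O3)cc2c1C[C@H](C)O | target

## Step count and least certain steps

Total: 17 steps. Longest linear sequence: 13 steps (steps 1–12 and 17, from 1 to 32); the branch from 22 to 29 is four steps (13–16).

**Step 7 (key step).** Three things can go wrong.
- The malonate carbanion may add to the wrong aryne terminus if the C6 methyl shields C5 more than the C8a methoxy group directs.
- Protonation of the C4a anion may outrun acyl transfer, so that only α-arylation results.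
- The crowded silyl triflate may release the aryne slowly, allowing side reactions of the fluoride-generated enolate.

Fallback, from phenol 4 back to ketone 15, with the two carbons set by formylation and cross-coupling instead of an aryne:
- ortho-formylation of 4 (MgCl2, Et3N, paraformaldehyde) should give 2-hydroxy-4,6-dimethoxy-3,5-dimethylbenzaldehyde F1;
- Tf2O/pyridine gives 2-formyl-3,5-dimethoxy-4,6-dimethylphenyl trifluoromethanesulfonate F2;
- Stille allylation (allyltributylstannane, Pd(PPh3)4, LiCl, DMF) gives 4,6-dimethoxy-3,5-dimethyl-2-(prop-2-en-1-yl)benzaldehyde F3;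
- Pinnick oxidation (NaClO2, NaH2PO4, 2-methyl-2-butene) gives 4,6-dimethoxy-3,5-dimethyl-2-(prop-2-en-1-yl)benzoic acid F4;
- MeI/K2CO3 gives methyl 4,6-dimethoxy-3,5-dimethyl-2-(prop-2-en-1-yl)benzoate F5;
- Wacker oxidation (PdCl2, CuCl, O2, DMF/H2O) gives 15.

**Step 10.** The enzyme may accept the bulky, hexasubstituted aryl ketone poorly, giving slow or incomplete reduction, or its facial selectivity may fall with so large a substituent. Fallback by resolution, from 15 back to 16: NaBH4 in MeOH at 0 °C gives racemic methyl 2-(2-hydroxypropyl)-4,6-dimethoxy-3,5-dimethylbenzoate F6. Candida antarctica lipase B with vinyl acetate should acylate the (R)-alcohol selectively to methyl 2-[(2R)-2-acetoxypropyl]-4,6-dimethoxy-3,5-dimethylbenzoate F7 and leave the (S)-alcohol 16, which is separated and lactonised as in step 10. This costs half of the material.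

**Step 12.** The hydride step may run past the hemiacetal: loss of a labile silyl group would expose a phenoxide that pushes out the C4 oxygen, and the resulting cation would be reduced further. Silylation of the chelated C8 hydroxyl may also be incomplete. Fallback with isolable silyl ethers, from 18 back to 21: TBSOTf/2,6-lutidine gives (3S)-6,8-bis[(tert-butyldimethylsilyl)oxy]-3,5,7-trimethyl-3,4-dihydro-1H-isochromen-1-one F8; i-Bu2AlH at −78 °C gives (3S)-6,8-bis[(tert-butyldimethylsilyl)oxy]-3,5,7-trimethyl-3,4-dihydro-1H-isochromen-1-ol F9; Bu4NF buffered with AcOH releases 21.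

**Step 17.** Several processes threaten this step.
- The amine may add to C2' of ring C and open it.
- Base may trigger retro-oxa-Michael opening and reclosure, eroding the configuration at C6'.
- The hindered, electron-rich aldehyde may condense slowly.
- The C2'' hydroxyl may add reversibly to the arylidene intermediate.

Fallback that builds ring C last under acid, from 21 and 25 to 32:
- Knoevenagel condensation of 21 with 25 (piperidine, EtOH) should give 3-acetyl-7-hydroxy-5-[(2S)-2-hydroxypropyl]-6,8-dimethyl-2H-chromen-2-one F10;
- TBSOTf/2,6-lutidine gives its bis-silyl ether, 3-acetyl-7-[(tert-butyldimethylsilyl)oxy]-5-{(2S)-2-[(tert-butyldimethylsilyl)oxy]propyl}-6,8-dimethyl-2H-chromen-2-one F11;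
- ester 23 is reduced with i-Bu2AlH at −78 °C to (3R)-3-[(tert-butyldimethylsilyl)oxy]butanal F12;
- a boron aldol reaction of F11 (Bu2BOTf, i-Pr2NEt) with F12 gives the β-hydroxy ketone F13 (epimers at the new carbinol, which is oxidised next);
- Dess–Martin periodinane gives the 1,3-diketone F14;
- aqueous HF in MeCN removes the three silyl groups and cyclodehydrates to 32.

## Further compounds

F1 | step 7 | 2-hydroxy-4,6-dimethoxy-3,5-dimethylbenzaldehyde | O=Cc1c(O)c(C)c(OC)c(C)c1OC
F2 | step 7 | 2-formyl-3,5-dimethoxy-4,6-dimethylphenyl trifluoromethanesulfonate | O=Cc1c(OS(=O)(=O)C(F)(F)F)c(C)c(OC)c(C)c1OC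
F3 | step 7 | 4,6-dimethoxy-3,5-dimethyl-2-(prop-2-en-1-yl)benzaldehyde | O=Cc1c(CC=C)c(C)c(OC)c(C)c1OC
F4 | step 7 | 4,6-dimethoxy-3,5-dimethyl-2-(prop-2-en-1-yl)benzoic acid | OC(=O)c1c(CC=C)c(C)c(OC)c(C)c1OC
F5 | step 7 | methyl 4,6-dimethoxy-3,5-dimethyl-2-(prop-2-en-1-yl)benzoate | COC(=O)c1c(CC=C)c(C)c(OC)c(C)c1OC
F6 | step 10 | methyl 2-(2-hydroxypropyl)-4,6-dimethoxy-3,5-dimethylbenzoate (racemic) | CC(O)Cc1c(C)c(OC)c(C)c(OC)c1C(=O)OC
F7 | step 10 | methyl 2-[(2R)-2-acetoxypropyl]-4,6-dimethoxy-3,5-dimethylbenzoate | C[C@@H](OC(C)=O)Cc1c(C)c(OC)c(C)c(OC)c1C(=O)OC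
F8 | step 12 | (3S)-6,8-bis[(tert-butyldimethylsilyl)oxy]-3,5,7-trimethyl-3,4-dihydro-1H-isochromen-1-one | C[C@H]1Cc2c(C)c(O[Si](C)(C)C(C)(C)C)c(C)c(O[Si](C)(C)C(C)(C)C)c2C(=O)O1
F9 | step 12 | (3S)-6,8-bis[(tert-butyldimethylsilyl)oxy]-3,5,7-trimethyl-3,4-dihydro-1H-isochromen-1-ol (C1 epimers) | C[C@H]1Cc2c(C)c(O[Si](C)(C)C(C)(C)C)c(C)c(O[Si](C)(C)C(C)(C)C)c2C(O)O1
F10 | step 17 | 3-acetyl-7-hydroxy-5-[(2S)-2-hydroxypropyl]-6,8-dimethyl-2H-chromen-2-one | CC(=O)c1cc2c(C[C@H](C)O)c(C)c(O)c(C)c2oc1=O
F11 | step 17 | 3-acetyl-7-[(tert-butyldimethylsilyl)oxy]-5-{(2S)-2-[(tert-butyldimethylsilyl)oxy]propyl}-6,8-dimethyl-2H-chromen-2-one | CC(=O)c1cc2c(C[C@H](C)O[Si](C)(C)C(C)(C)C)c(C)c(O[Si](C)(C)C(C)(C)C)c(C)c2oc1=O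
F12 | step 17 | (3R)-3-[(tert-butyldimethylsilyl)oxy]butanal | C[C@@H](O[Si](C)(C)C(C)(C)C)CC=O
F13 | step 17 | 7-[(tert-butyldimethylsilyl)oxy]-3-{(5R)-5-[(tert-butyldimethylsilyl)oxy]-3-hydroxyhexanoyl}-5-{(2S)-2-[(tert-butyldimethylsilyl)oxy]propyl}-6,8-dimethyl-2H-chromen-2-one (epimers at the hydroxyl carbon) | C[C@@H](O[Si](C)(C)C(C)(C)C)CC(O)CC(=O)c1cc2c(C[C@H](C)O[Si](C)(C)C(C)(C)C)c(C)c(O[Si](C)(C)C(C)(C)C)c(C)c2oc1=O
F14 | step 17 | (5R)-5-[(tert-butyldimethylsilyl)oxy]-1-[7-[(tert-butyldimethylsilyl)oxy]-5-{(2S)-2-[(tert-butyldimethylsilyl)oxy]propyl}-6,8-dimethyl-2-oxo-2H-chromen-3-yl]hexane-1,3-dione | C[C@@H](O[Si](C)(C)C(C)(C)C)CC(=O)CC(=O)c1cc2c(C[C@H](C)O[Si](C)(C)C(C)(C)C)c(C)c(O[Si](C)(C)C(C)(C)C)c(C)c2oc1=O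
A1 | alternative 1 | 2,6-dimethyl-5-[(2S)-2-(tert-butyldimethylsilyloxy)propyl]-3-(triisopropylsilyloxy)phenol | Cc1c(O)c(C)c(O[Si](C(C)C)(C(C)C)C(C)C)cc1C[C@H](C)O[Si](C)(C)C(C)(C)C
A2 | alternative 1 | 3-[(2S)-2-(tert-butyldimethylsilyloxy)propyl]-4-methylcyclobut-2-en-1-one | CC1C(=O)C=C1C[C@H](C)O[Si](C)(C)C(C)(C)C
A3 | alternative 1 | triisopropyl(prop-1-yn-1-yloxy)silane | CC#CO[Si](C(C)C)(C(C)C)C(C)C
A4 | alternative 2 | 7-(tert-butyldimethylsilyloxy)-3-[(5R)-5-(tert-butyldimethylsilyloxy)-3-oxohex-1-yn-1-yl]-5-[(2S)-2-(tert-butyldimethylsilyloxy)propyl]-6,8-dimethyl-2H-chromen-2-one | Cc1c(O[Si](C)(C)C(C)(C)C)c(C)c2oc(=O)c(C#CC(=O)C[C@@H](C)O[Si](C)(C)C(C)(C)C)cc2c1C[C@H](C)O[Si](C)(C)C(C)(C)C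
A5 | alternative 2 | 7-(tert-butyldimethylsilyloxy)-5-[(2S)-2-(tert-butyldimethylsilyloxy)propyl]-3-ethynyl-6,8-dimethyl-2H-chromen-2-one | Cc1c(O[Si](C)(C)C(C)(C)C)c(C)c2oc(=O)c(C#C)cc2c1C[C@H](C)O[Si](C)(C)C(C)(C)C
A6 | alternative 2 | carbon monoxide | [C-]#[O+]
A7 | alternative 2 | tert-butyl{[(2R)-1-iodopropan-2-yl]oxy}dimethylsilane | IC[C@@H](C)O[Si](C)(C)C(C)(C)C
A8 | alternative 3 | 7-(tert-butyldimethylsilyloxy)-5-[(2S)-2-(tert-butyldimethylsilyloxy)propyl]-6,8-dimethyl-3-[(2R)-2-methyl-4-oxo-3,4-dihydro-2H-pyran-6-yl]-2H-chromen-2-one | Cc1c(O[Si](C)(C)C(C)(C)C)c(C)c2oc(=O)c(C3=CC(=O)C[C@@H](C)O3)cc2c1C[C@H](C)O[Si](C)(C)C(C)(C)C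
A9 | alternative 3 | 3-[1,3-bis(trimethylsilyloxy)buta-1,3-dien-1-yl]-7-(tert-butyldimethylsilyloxy)-5-[(2S)-2-(tert-butyldimethylsilyloxy)propyl]-6,8-dimethyl-2H-chromen-2-one | Cc1c(O[Si](C)(C)C(C)(C)C)c(C)c2oc(=O)c(C(O[Si](C)(C)C)=CC(=C)O[Si](C)(C)C)cc2c1C[C@H](C)O[Si](C)(C)C(C)(C)C
A10 | alternative 3 | acetaldehyde | CC=O
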